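The trap in this flask is to see Z climb in straight lines and call it first order in X.

| setting | noon | winter | autumn | flask |
|---|---|---|---|---|
| D | 0.020 M | 0.020 M | 0.030 M | 0.020 M |
| E | 3.4 mM (held) | 3.4 mM (held) | 3.4 mM (held) | 3.4 mM (held) |
| X | 0.075 mM | 0.11 mM | 0.15 mM | 0.15 mM |
| remark | run made earlier | run made earlier | run made earlier |  |

| run | time / h | Z / % | D / % |
|---|---|---|---|
| noon | 0.200 | 3.0 | 97.3 |
| noon | 0.667 | 14.3 | 86.6 |
| noon | 1.33 | 29.8 | 70.8 |
| noon | 2.00 | 44.2 | 56.0 |
| noon | 2.50 | 56.1 | 43.3 |
| winter | 0.500 | 13.1 | 87.0 |
| winter | 1.00 | 28.4 | 70.4 |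
| winter | 1.50 | 44.9 | 54.4 |
| winter | 2.00 | 62.2 | 37.3 |
| winter | 2.50 | 78.7 | 22.3 |
| autumn | 0.500 | 11.4 | 88.2 |
| autumn | 1.00 | 25.8 | 73.9 |
| autumn | 1.50 | 39.1 | 61.3 |
| autumn | 2.00 | 52.8 | 46.7 |
| autumn | 2.50 | 68.0 | 33.2 |

(readings scatter by 0.5 percentage points)

- at the start none of E is in solution

1. apparent order in X when 50 % of the D are converted (percent change of the rate of making Z for one percent more X charged)

We count rates as fractions of the flask's D charge per hour, and we treat D as having no effect (zero order in D), since each Z line runs straight while D falls. The flask should then run like the autumn run, which has the same X, at 0.424 h⁻¹; the winter run gives 0.328 h⁻¹.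

The first way is the chord between these two runs, which gives an order of 0.832. That chord belongs to a mean rate of 0.376 h⁻¹, though, and not to the flask.

The second way uses the lag. Run back, the lines meet zero Z late, on average after 0.0989 h in the winter and autumn runs, though the noon run reads 0.0399 h, which we set aside. No E is in solution at the start, so we read that lag as the time dissolved E takes to reach its working level. Saturation over lag then gives our rough estimate of the ceiling, the rate at which E enters a solution empty of it, 1.72 h⁻¹. If the rate follows X times dissolved E, and dissolved E sags in proportion to the rate, the order is one minus rate over ceiling.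

At the chord's rate this gives 0.781, lower than the chord by 0.0506, so the two ways part and this proves neither. The chord flatters the flask, whose rate is higher, and our reckoning for the flask is 0.753.

The forecast, which took the cap to be “probably E supply”, gave 0.84.

The flask gives 0.75.

    G + X → J (k = 737 M⁻¹ min⁻¹)
    D + J → Q (k = 2860 M⁻¹ min⁻¹)
    Q → X + Z (k = 2.35 min⁻¹)
    E ⇌ G, rate k4*(csat - [G]) (kL = 0.110 min⁻¹)

At 1.28 h the flask makes Z at 0.412 h⁻¹, which is 24.0 % of the ceiling we read from the lag, and one minus that share is 0.760. The scheme's constants put E's entry into a solution empty of it at 1.12 h⁻¹, lower than that reading, and one minus rate over this entry is 0.633, under the flask's order, so the closeness of our figure is no check of the rule. Through 1.25 h, E passed into G, held at 0.00215 M, while the cycle turned D into Z with the catalyst lying as X 57.9 %, Q 39.0 % and J 3.12 %. By 2.50 h, with D down to 2.70 %, J stood at 38.1 % of the catalyst charged.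

The numbers in the tables were generated by integration with made-up constants; the scatter is artificial.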